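17.4 d is the number I carry: the formation half-time H (a second-order half-life), the time in which pairing of starting material, with no other step running, brings target to half the charge, here at 0.10 M and 5 °C. At a fixed temperature and with pairing alone, H grows as the charge shrinks, and the target after time t is F = t/(t+H), in percent of the charge.

| flask | starting material | protic impurity | temperature | remark | time |
|---|---|---|---|---|---|
| birch | 0.14 M | 0.10 M | 5 °C | run made earlier |  |
| oak | 0.22 M | 0.10 M | 40 °C | run made earlier |  |
| maple | 0.10 M | 0.20 M | 5 °C | run made earlier |  |
| Tuesday's | 0.10 M | 0.100 M | 10 °C |  | 10 d |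
| Wednesday's | 0.10 M | 0.100 M | 70 °C |  | 10 d |
| Saturday's | 0.10 M | 0.100 M | 30 °C |  | 10 d |
| Thursday's | 0.10 M | 0.100 M | 50 °C |  | 10 d |

- birch (time / d: target / %): 1.25: 7.4; 2.50: 15.2; 3.00: 20.1; 5.00: 28.4; 6.00: 30.4; 8.00: 39.1
- oak (time / h: target / %): 3.00: 19.9; 6.00: 36.7; 10.0: 46.8; 15.0: 56.3; 25.0: 66.0; 40.0: 73.3
- maple (time / d: target / %): 1.67: 7.7; 3.00: 15.3; 5.00: 20.4; 6.00: 24.6; 8.00: 31.2

(standard deviation of a reading: 1 percentage point)

- percent here means starting material units held: one target or over-reaction product counts as two
- steps thought possible: 2 starting material -> target; target -> over-reaction product; starting material + protic impurity -> quenched substrate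

- the flask that comes out highest in amount of target, in percent of the starting material charged, or "all alike" when all lie within 1.5 percentage points (Tuesday's / Wednesday's / Saturday's / Thursday's / all alike)
- target at the end, in percent of the starting material charged, Tuesday's
- target at the end, in percent of the starting material charged, Wednesday's
- target at the end, in percent of the starting material charged, Saturday's
- target at the end, in percent of the starting material charged, Thursday's

1. I get that H from birch's last reading, 39.1 % at 8.00 d, scaled from its charge of 0.14 M to 0.10 M.
2. Maple is charged at 0.10 M with twice the protic impurity of birch, and its last reading gives 17.6 d. So at 5 °C the values of H read from birch and maple agree within the scatter of these readings.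
3. Oak's reading at 6.00 h, scaled the same way, gives 0.949 d at 40 °C.
4. I take ln H as a straight line in 1/T, T being the absolute temperature. That gives 2.04 d for Saturday's and 0.464 d for Thursday's.
5. Over 10 d, F is 83.1 % for Saturday's and 95.6 % for Thursday's, a gap of 12 percentage points.
6. Now I turn the question round. For Thursday's to finish above Saturday's, its fall below F may exceed Saturday's fall by less than that gap, and no further.
7. Oak's last reading stands 6.1 points below oak's own F at 40.0 h, but oak ran at 40 °C, the temperature of neither flask. I commit to Saturday's as the likelier flask and leave Thursday's open.
8. The forecast says Saturday's, with 46 % for Tuesday's, 3 % for Wednesday's, 72 % for Saturday's and 30 % for Thursday's: “Saturday's should be best; the hot flasks are the most uncertain”.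

The simulation gives Saturday's as highest, with 46.6 % for Tuesday's, 4.13 % for Wednesday's, 73.7 % for Saturday's and 59.5 % for Thursday's. The forecast's Thursday's stands 29 points too low.

    2 starting material → target (k = 1.50 M⁻¹ h⁻¹, Ea = 59.0 kJ mol⁻¹)
    target → over-reaction product (k = 0.0110 h⁻¹, Ea = 130 kJ mol⁻¹)
    starting material + protic impurity → quenched substrate (k = 1.10 M⁻¹ h⁻¹, Ea = 93.0 kJ mol⁻¹)
    (constants at 70 °C)

Saturday's ends 9.4 points below its F, and Thursday's ends 36 points below its F. Thursday's extra fall is therefore 27 points, more than the gap, and Saturday's finishes 14 points ahead. The neighbour is a repeat of Saturday's at 5 °C. There my H is 17.4 d and F over 10 d is 36.5 %. That neighbour gives 36.1 % of target and still holds 62.9 % of the charge as starting material.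

(The data are simulated from invented constants.)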